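**Retrosynthetic overview**
- The last step cuts the benzylic CH2–C(aryl) bond of the central ring. The halves are an N-acyloxyphthalimide of an (R)-3-aryloxybutanoic acid (propenyl-ring half, one carboxyl carbon longer) and a 4-bromo-2,6-dimethoxyphenyl ether that already carries the erythro acetoxy side chain. They are joined by Ni-electrocatalytic decarboxylative arylation.
- Enabling feature: the CH2 is an unhindered primary sp3 carbon. Its neighbour, the O-bearing CH(CH3) stereocentre, is β to it, so a radical at CH2 leaves that centre untouched. The ring carbon it joins is para to the central ring's ether oxygen and lies between two free ring CH positions, which is where 4-bromo-2,6-dimethoxyphenol carries its bromine. CH2 plus one carboxyl carbon maps onto chiral-pool 3-hydroxybutanoate.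
- Acid half: 4-allylsyringol is isomerised to the (E)-propenylphenol, coupled with ethyl (S)-3-hydroxybutanoate by Mitsunobu inversion, saponified and converted to the N-hydroxyphthalimide ester.
- Bromide half: 4-bromo-2,6-dimethoxyphenol and ethyl (S)-lactate are coupled by Mitsunobu inversion, followed by Weinreb amide, aryl Grignard addition, chelation-controlled reduction (the carbinol centre is relayed from the lactate centre) and acetylation.
- No ring is formed; the three benzene rings are bought and only decorated.

Key step: step 10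

Remark on the chemistry: the SMILES is read as E alkene, R at both aryloxy-bearing CH(CH3) carbons and S at the acetoxy carbon (erythro); the aryl Grignard reagent is taken as the purchased THF solution.

**Route**

Step 1
Reactants: 1 4-allyl-2,6-dimethoxyphenol
Product: 2 2,6-dimethoxy-4-[(E)-prop-1-en-1-yl]phenol
Conditions: RuHCl(CO)(PPh3)3 (cat.), toluene, 80 °C
Reagents that add atoms: none
Why: Ru–H-catalysed allyl-to-propenyl isomerisation (hydrometalation/β-hydride elimination) moves the double bond into conjugation with the arene and should give the thermodynamically favoured E alkene, the free phenol being tolerated.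

Step 2
Reactants: 2 2,6-dimethoxy-4-[(E)-prop-1-en-1-yl]phenol; 3 ethyl (S)-3-hydroxybutanoate
Product: 4 ethyl (3R)-3-{2,6-dimethoxy-4-[(E)-prop-1-en-1-yl]phenoxy}butanoate
Conditions: PPh3, DIAD, THF, 0 °C → rt
Reagents that add atoms: none
Why: Mitsunobu etherification, in which the acidic phenol displaces the oxyphosphonium of the secondary alcohol by SN2 with inversion, so the bought (S)-carbinol should become the (R)-aryl ether stereocentre of the target.

Step 3
Reactants: 4 ethyl (3R)-3-{2,6-dimethoxy-4-[(E)-prop-1-en-1-yl]phenoxy}butanoate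
Product: 5 (3R)-3-{2,6-dimethoxy-4-[(E)-prop-1-en-1-yl]phenoxy}butanoic acid
Conditions: LiOH·H2O, THF/H2O, 0 °C → rt; then 1 M HCl to pH 3, 0 °C
Reagents that add atoms: lithium hydroxide, [Li+].[OH-]
Why: Ester saponification at low temperature should be faster than E1cB loss of the β-aryloxide, the stereocentre is not α to the carbonyl, and brief cold acidification should spare the acid-sensitive propenylarene.

Step 4
Reactants: 5 (3R)-3-{2,6-dimethoxy-4-[(E)-prop-1-en-1-yl]phenoxy}butanoic acid
Product: 6 1,3-dioxoisoindolin-2-yl (3R)-3-{2,6-dimethoxy-4-[(E)-prop-1-en-1-yl]phenoxy}butanoate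
Conditions: N-hydroxyphthalimide, DIC, DMAP (cat.), CH2Cl2, 0 °C → rt
Reagents that add atoms: N-hydroxyphthalimide, O=C1c2ccccc2C(=O)N1O
Why: Carbodiimide (Steglich-type) esterification should give the isolable redox-active ester without touching the stereocentre.

Step 5
Reactants: 7 4-bromo-2,6-dimethoxyphenol; 8 ethyl (S)-lactate
Product: 9 ethyl (2R)-2-(4-bromo-2,6-dimethoxyphenoxy)propanoate
Conditions: PPh3, DIAD, THF, 0 °C → rt
Reagents that add atoms: none
Why: Mitsunobu reaction of a lactate ester with a phenol, an α-carbonyl-activated SN2 with clean inversion and no E1cB pathway, should set the (R)-aryloxy stereocentre of the acetoxy side chain.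

Step 6
Reactants: 9 ethyl (2R)-2-(4-bromo-2,6-dimethoxyphenoxy)propanoate
Product: 10 (2R)-2-(4-bromo-2,6-dimethoxyphenoxy)-N-methoxy-N-methylpropanamide
Conditions: MeNH(OMe)·HCl, i-PrMgCl, THF, −20 → 0 °C
Reagents that add atoms: N,O-dimethylhydroxylamine hydrochloride, CNOC.Cl
Why: Weinreb amide formation by aminolysis with the chloromagnesium amide at low temperature, where the electron-rich aryl bromide should not undergo Br/Mg exchange and the α-stereocentre should be retained.

Step 7
Reactants: 10 (2R)-2-(4-bromo-2,6-dimethoxyphenoxy)-N-methoxy-N-methylpropanamide; 11 3,4,5-trimethoxyphenylmagnesium bromide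
Product: 12 (2R)-2-(4-bromo-2,6-dimethoxyphenoxy)-1-(3,4,5-trimethoxyphenyl)propan-1-one
Conditions: THF, −20 → 0 °C; aq. NH4Cl
Reagents that add atoms: none
Why: Weinreb ketone synthesis, in which the chelated tetrahedral adduct stops the aryl Grignard at single addition and releases the ketone on work-up, the aryl bromide being inert to an aryl Grignard at this temperature.

Step 8
Reactants: 12 (2R)-2-(4-bromo-2,6-dimethoxyphenoxy)-1-(3,4,5-trimethoxyphenyl)propan-1-one
Product: 13 (1S,2R)-2-(4-bromo-2,6-dimethoxyphenoxy)-1-(3,4,5-trimethoxyphenyl)propan-1-ol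
Conditions: Zn(BH4)2 (ethereal solution), Et2O/CH2Cl2, −20 → 0 °C; aq. NH4Cl
Reagents that add atoms: none
Why: Chelation-controlled (Cram-chelate) hydride reduction, in which Zn(II) bridges the carbonyl oxygen and the α-aryloxy oxygen (helped by an ortho-methoxy group) and hydride enters on the side of the α-hydrogen, opposite the α-methyl, should give the anti (erythro) 1S,2R alcohol by substrate control from the lactate-derived centre.

Step 9
Reactants: 13 (1S,2R)-2-(4-bromo-2,6-dimethoxyphenoxy)-1-(3,4,5-trimethoxyphenyl)propan-1-ol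
Product: 14 (1S,2R)-2-(4-bromo-2,6-dimethoxyphenoxy)-1-(3,4,5-trimethoxyphenyl)propyl acetate
Conditions: Ac2O, pyridine, DMAP (cat.), CH2Cl2, 0 °C → rt
Reagents that add atoms: acetic anhydride, CC(=O)OC(C)=O
Why: DMAP-catalysed O-acylation of the secondary benzylic alcohol breaks no C–O bond, so the configuration should be retained.

Step 10
Reactants: 6 1,3-dioxoisoindolin-2-yl (3R)-3-{2,6-dimethoxy-4-[(E)-prop-1-en-1-yl]phenoxy}butanoate; 14 (1S,2R)-2-(4-bromo-2,6-dimethoxyphenoxy)-1-(3,4,5-trimethoxyphenyl)propyl acetate
Product: 15 (1S,2R)-2-{4-[(2R)-2-{2,6-dimethoxy-4-[(E)-prop-1-en-1-yl]phenoxy}propyl]-2,6-dimethoxyphenoxy}-1-(3,4,5-trimethoxyphenyl)propyl acetate (target)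
Conditions: 6 (1.5 equiv), 14 (1.0 equiv), NiCl2·6H2O (cat.), 2,2'-bipyridine (cat.), AgNO3 (substoich.), NMP, rt, undivided cell, Mg(+)/RVC(−), constant current
Reagents that add atoms: none
Why: The N-acyloxyphthalimide 6 accepts one electron (from Ni(I) or the silver-coated cathode) and fragments to CO2, phthalimide anion and the primary radical ArO–CH(CH3)–CH2•, while (bpy)Ni(0) inserts into the C–Br bond of 14; radical capture gives an aryl(alkyl)Ni(III) species whose reductive elimination forms the CH2–C(aryl) bond, and the cathode regenerates low-valent nickel as the Mg anode dissolves. The closest known reaction type is the Ni-electrocatalytic decarboxylative C(sp3)–C(sp2) coupling of redox-active esters of primary acids with aryl bromides. No ring is closed and no stereocentre is formed: the ether stereocentre of 6 is β to the radical carbon and the two centres of 14 are remote, so all three should be carried through unchanged. The step needs cross-coupling to outrun β-scission of the β-aryloxy radical, aryl homocoupling and radical addition to the propenylarene; the unhindered primary radical, the C–Br bond flanked by two ring CH groups and fast radical capture by nickel at room temperature should secure this. The sacrificial Mg anode keeps the anode potential below the oxidation potentials of the electron-rich arenes and the propenyl group, and the benzylic acetate and methyl ethers should not be reduced at the potential at which the redox-active ester is consumed.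

**Compound list**
1 | 4-allyl-2,6-dimethoxyphenol | C=CCc1cc(OC)c(O)c(OC)c1 | starting material
2 | 2,6-dimethoxy-4-[(E)-prop-1-en-1-yl]phenol | C/C=C/c1cc(OC)c(O)c(OC)c1 | intermediate
3 | ethyl (S)-3-hydroxybutanoate | CCOC(=O)C[C@H](C)O | starting material
4 | ethyl (3R)-3-{2,6-dimethoxy-4-[(E)-prop-1-en-1-yl]phenoxy}butanoate | C/C=C/c1cc(OC)c(O[C@H](C)CC(=O)OCC)c(OC)c1 | intermediate
5 | (3R)-3-{2,6-dimethoxy-4-[(E)-prop-1-en-1-yl]phenoxy}butanoic acid | C/C=C/c1cc(OC)c(O[C@H](C)CC(=O)O)c(OC)c1 | intermediate
6 | 1,3-dioxoisoindolin-2-yl (3R)-3-{2,6-dimethoxy-4-[(E)-prop-1-en-1-yl]phenoxy}butanoate | C/C=C/c1cc(OC)c(O[C@H](C)CC(=O)ON2C(=O)c3ccccc3C2=O)c(OC)c1 | intermediate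
7 | 4-bromo-2,6-dimethoxyphenol | COc1cc(Br)cc(OC)c1O | starting material
8 | ethyl (S)-lactate | CCOC(=O)[C@H](C)O | starting material
9 | ethyl (2R)-2-(4-bromo-2,6-dimethoxyphenoxy)propanoate | COc1cc(Br)cc(OC)c1O[C@H](C)C(=O)OCC | intermediate
10 | (2R)-2-(4-bromo-2,6-dimethoxyphenoxy)-N-methoxy-N-methylpropanamide | COc1cc(Br)cc(OC)c1O[C@H](C)C(=O)N(C)OC | intermediate
11 | 3,4,5-trimethoxyphenylmagnesium bromide | COc1cc([Mg]Br)cc(OC)c1OC | starting material
12 | (2R)-2-(4-bromo-2,6-dimethoxyphenoxy)-1-(3,4,5-trimethoxyphenyl)propan-1-one | COc1cc(Br)cc(OC)c1O[C@H](C)C(=O)c2cc(OC)c(OC)c(OC)c2 | intermediate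
13 | (1S,2R)-2-(4-bromo-2,6-dimethoxyphenoxy)-1-(3,4,5-trimethoxyphenyl)propan-1-ol | COc1cc(Br)cc(OC)c1O[C@H](C)[C@@H](O)c2cc(OC)c(OC)c(OC)c2 | intermediate
14 | (1S,2R)-2-(4-bromo-2,6-dimethoxyphenoxy)-1-(3,4,5-trimethoxyphenyl)propyl acetate | COc1cc(Br)cc(OC)c1O[C@H](C)[C@@H](OC(C)=O)c2cc(OC)c(OC)c(OC)c2 | intermediate
15 | (1S,2R)-2-{4-[(2R)-2-{2,6-dimethoxy-4-[(E)-prop-1-en-1-yl]phenoxy}propyl]-2,6-dimethoxyphenoxy}-1-(3,4,5-trimethoxyphenyl)propyl acetate | C/C=C/c1cc(OC)c(O[C@H](C)Cc2cc(OC)c(O[C@H](C)[C@@H](OC(C)=O)c3cc(OC)c(OC)c(OC)c3)c(OC)c2)c(OC)c1 | target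

**Step count**
Total: 10 steps. Longest linear sequence: 6 steps (steps 5, 6, 7, 8, 9, 10); the other branch is 5 steps (steps 1, 2, 3, 4, 10).

**Steps most likely to fail**

Step 10. The primary radical or its alkyl–nickel successor may lose the β-aryloxy group (β-scission or β-aryloxide elimination to propene and phenoxide). Protodebromination or homocoupling of the aryl bromide may also outrun the cross-coupling, or the radical may add to the propenylarene. The fallback sets out from 13 and returns at 15; it forms the same CH2–aryl bond by a two-electron path with an electrophile that cannot fragment in this way. Alcohol 13 would be silylated (TBSOTf, 2,6-lutidine, CH2Cl2) to the tert-butyldimethylsilyl ether F1. Bromine–lithium exchange (n-BuLi, THF, −78 °C) and BF3·OEt2-promoted opening of (S)-propylene oxide at its CH2 terminus would give the (S)-1-arylpropan-2-ol F2. Mitsunobu etherification of F2 with phenol 2 (PPh3, DIAD, inversion to R) would give the silyl-protected triaryl ether F3. TBAF in THF would release the benzylic alcohol F4, and acetylation as in step 9 would give 15.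

Step 2. The activated β-hydroxy ester may eliminate to ethyl crotonate faster than the di-ortho-substituted phenol can displace it, or conversion may stall. The fallback sets out from 2 and returns at 15; it replaces the β-hydroxy ester by the lactate, which has no E1cB pathway, and changes the radical precursor. Phenol 2 and ethyl (S)-lactate 8 under Mitsunobu conditions would give the (R)-2-aryloxypropanoate F5. LiAlH4 (THF, 0 °C) would give the primary alcohol F6, and CBr4/PPh3 (CH2Cl2, 0 °C) would give the primary bromide F7. Nickel-catalysed reductive cross-electrophile coupling of F7 with aryl bromide 14 (NiBr2·glyme, 4,4'-di-tert-butyl-2,2'-bipyridine, NaI, Zn, DMA, rt) would form the same CH2–aryl bond and give 15; steps 3 and 4 are then not needed.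

Step 8. Facial selectivity may be poor if the weakly basic aryl ether oxygen does not hold zinc in a chelate, so that open-chain (Felkin-type) delivery gives the threo epimer. The fallback sets out from 12 and returns at 13; it moves the control element from the substrate to a catalyst. Noyori asymmetric transfer hydrogenation with RuCl(p-cymene)[(R,R)-TsDPEN] in HCO2H/Et3N at rt should set the carbinol centre as S, the aryl/alkyl differentiation of the catalyst overriding the chelation question. This fallback makes no new compound (F0).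

**Further compounds**
F1 | step 10 | tert-butyl{[(1S,2R)-2-(4-bromo-2,6-dimethoxyphenoxy)-1-(3,4,5-trimethoxyphenyl)propyl]oxy}dimethylsilane | COc1cc(Br)cc(OC)c1O[C@H](C)[C@@H](O[Si](C)(C)C(C)(C)C)c2cc(OC)c(OC)c(OC)c2
F2 | step 10 | (2S)-1-[4-{[(1S,2R)-1-(tert-butyldimethylsilyloxy)-1-(3,4,5-trimethoxyphenyl)propan-2-yl]oxy}-3,5-dimethoxyphenyl]propan-2-ol | C[C@H](O)Cc1cc(OC)c(O[C@H](C)[C@@H](O[Si](C)(C)C(C)(C)C)c2cc(OC)c(OC)c(OC)c2)c(OC)c1
F3 | step 10 | tert-butyldimethylsilyl ether of the deacetyl target | C/C=C/c1cc(OC)c(O[C@H](C)Cc2cc(OC)c(O[C@H](C)[C@@H](O[Si](C)(C)C(C)(C)C)c3cc(OC)c(OC)c(OC)c3)c(OC)c2)c(OC)c1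
F4 | step 10 | (1S,2R)-2-{4-[(2R)-2-{2,6-dimethoxy-4-[(E)-prop-1-en-1-yl]phenoxy}propyl]-2,6-dimethoxyphenoxy}-1-(3,4,5-trimethoxyphenyl)propan-1-ol | C/C=C/c1cc(OC)c(O[C@H](C)Cc2cc(OC)c(O[C@H](C)[C@@H](O)c3cc(OC)c(OC)c(OC)c3)c(OC)c2)c(OC)c1
F5 | step 2 | ethyl (2R)-2-{2,6-dimethoxy-4-[(E)-prop-1-en-1-yl]phenoxy}propanoate | C/C=C/c1cc(OC)c(O[C@H](C)C(=O)OCC)c(OC)c1
F6 | step 2 | (2R)-2-{2,6-dimethoxy-4-[(E)-prop-1-en-1-yl]phenoxy}propan-1-ol | C/C=C/c1cc(OC)c(O[C@H](C)CO)c(OC)c1
F7 | step 2 | 2-{[(2R)-1-bromopropan-2-yl]oxy}-1,3-dimethoxy-5-[(E)-prop-1-en-1-yl]benzene | C/C=C/c1cc(OC)c(O[C@H](C)CBr)c(OC)c1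
F0 | step 8 | none | none
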